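The runs come from a simulation from invented constants; noise was put on by code.

**Early times.** By the first noon reading, at 2.00 h, the substrate stands at 0 % and the target at 95.6 %, and the later noon target readings stay level within the scatter. The new flask takes the noon partner charge but less substrate.

| flask | substrate | partner | remark | time |
|---|---|---|---|---|
| noon | 0.14 M | 0.20 M | run made earlier |  |
| dusk | 0.22 M | 0.20 M | run made earlier |  |
| spring | 0.10 M | 0.30 M | run made earlier |  |
| flask | 0.10 M | 0.200 M |  | 12 h |

| run | time / h | substrate / % | target / % | isomer of the product / % |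
|---|---|---|---|---|
| noon | 2.00 | 0 | 95.6 | 4.3 |
| noon | 4.00 | 1.4 | 95.8 | 3.7 |
| noon | 6.00 | 0 | 95.5 | 3.8 |
| noon | 8.00 | 0.9 | 96.1 | 3.7 |
| noon | 10.0 | 0 | 96.4 | 3.4 |
| noon | 12.0 | 0.2 | 96.4 | 3.9 |
| noon | 15.0 | 0 | 95.5 | 4.2 |
| dusk | 1.00 | 7.6 | 84.8 | 6.1 |
| dusk | 2.00 | 8.2 | 83.4 | 6.8 |
| dusk | 2.50 | 8.6 | 83.6 | 7.5 |
| dusk | 4.00 | 7.4 | 84.0 | 7.9 |
| dusk | 6.00 | 8.5 | 83.3 | 7.2 |
| dusk | 10.0 | 8.2 | 83.0 | 6.8 |
| dusk | 15.0 | 8.1 | 83.6 | 7.6 |
| spring | 1.33 | 0 | 98.5 | 1.3 |
| spring | 4.00 | 0.3 | 98.0 | 1.4 |
| spring | 6.00 | 0.1 | 98.5 | 2.0 |
| spring | 10.0 | 0.6 | 97.8 | 1.8 |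
| spring | 15.0 | 0.3 | 97.7 | 1.8 |

(scatter of a reading: 0.5 percentage points)

1. which holds at 12 h: what has brought the reaction to rest, or that it has not come to rest (forward and back rates have come level / the partner has run out first / all of the substrate has reacted / it is still moving)
2. part of the substrate gone at 12 h
3. the target standing at 12 h, as a percentage of the substrate charged
4. the isomer of the product standing at 12 h, as a percentage of the substrate charged

- on the list of suspects stand: substrate <-> tight pair; tight pair <-> loose pair; partner + tight pair -> target; partner + loose pair -> isomer of the product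
- the reaction counts as stopped when no species that holds the substrate changes by six tenths of a point or more over the second half of the time

**Partner excess.** Each product takes one partner, so the charges are compared by subtraction. Partner charged minus substrate charged, 0.100 M for the flask, is the partner excess, and equal charges are the zero of its scale. Below zero, partner is the limiting reagent: the dusk run, at −0.0200 M, still shows 8.1 % substrate at its last reading.

**Noon against flask.** The noon run, at 0.0600 M, and the flask both stand above zero, so substrate limits each. That leaves 30.0 % of the noon partner and 50.0 % of the flask partner. The mean isomer reading is 3.86 % for noon and 1.66 % for the spring run, whose excess is 0.200 M. The flask excess is larger than the noon one and smaller than the spring one, so my own reckoning places its isomer between those two readings.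

**The forecast.** It expects "all of the substrate has reacted", with conversion 100 % (99.3 % to 100 %), target 96.9 % (96 % to 97.6 %) and isomer 3.1 % (2.6 % to 3.6 %). Its ground is that “partner traps the tight pair before it can relax to the loose pair”. Its isomer range is narrower than my bracket and lies inside it.

**The result.** At 12 h the flask gives "all of the substrate has reacted", with conversion 100 %, target 96.9 % and isomer 3.12 %.

    substrate ⇌ tight pair (K = 0.0610, k = 0.0950 min⁻¹)
    tight pair ⇌ loose pair (K = 1.00, k = 4.30 min⁻¹)
    partner + tight pair → target (k = 910 M⁻¹ min⁻¹)
    partner + loose pair → isomer of the product (k = 2200 M⁻¹ min⁻¹)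

**Trapping rate.** In the flask at 0.123 h, partner consumes tight pair at 32 times the forward rate of tight pair to loose pair, and 50 % of the partner remains at 12 h, the share the excess gave. A second flask, with 0.40 M substrate and the same partner, has an excess of −0.200 M. Its partner stands at 0 % at 12.0 h, with target and isomer together at 50.0 % and substrate at 44.6 %.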